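**Plan**
- Retrosynthesis: the ring A enone goes back to an allylic carbinol that differs from the ring B carbinol only in its silyl group. The central C14=C15–C15'=C14' diene goes back to a 15,15'-yne-14,14'-diol, which is cut at C14–C15 and C15'–C14' into two C19 pentaenals and acetylene.
- Enabling feature: the retro skeleton (exocyclic C6=C7 and C6'=C7' on rings A and B) places an E,E-diene at C14=C15–C15'=C14'. Removing two hydroxyls from a C14,C14'-diol across a C15≡C15' triple bond gives exactly this diene, so acetylene can supply C15 and C15'.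
- Each C19 aldehyde is cut at C12=C13, C10=C11 and C8=C9 (HWE, Wittig, HWE) and at C6–C7 (ethynylation, then Meyer–Schuster shift) back to ketoisophorone.
- Forward: one C19 aldehyde is built linearly on the ketoisophorone ring (no ring is formed anywhere). Part of it is re-silylated (TBS to TMS) as the ring A partner, and both aldehydes are joined with ethynylmagnesium bromide in one pot. Reductive elimination, equilibration, ring A oxidation and desilylation finish the route.
- Stereochemistry: C3' (S) comes from asymmetric transfer hydrogenation of ketoisophorone and is not touched again. The ring A carbinol is oxidized away. Alkene geometry comes from E-selective olefinations and an iodine equilibration.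

Key step: step 14

Assumption: carotenoid numbering is used (ring A C1–C6, chain C7–C15, primed numbers for the ring B half), and the 6E/6'E geometry (chain syn to C1/C1') is taken to be the thermodynamically preferred one, so equilibrating steps converge on it. TBS = tert-butyldimethylsilyl, TMS = trimethylsilyl.

**Route**

Step 1
Reactants: 1 ketoisophorone
Product: 2 (4S)-4-hydroxy-2,6,6-trimethylcyclohex-2-en-1-one
Conditions: RuCl(p-cymene)[(S,S)-TsDPEN] (0.5 mol%), KOH (1 mol%), iPrOH, rt
Reagents that add atoms: none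
Why: Noyori–Ikariya asymmetric transfer hydrogenation should reduce only the unhindered C4 carbonyl (C1 is shielded by the gem-dimethyl carbon and the C2 methyl), and the (S,S) ligand is chosen so that hydride reaches the face giving the S carbinol, the enone π-system taking the place an aryl group has in the usual CH–π model.

Step 2
Reactants: 2 (4S)-4-hydroxy-2,6,6-trimethylcyclohex-2-en-1-one
Product: 3 (4S)-4-(tert-butyldimethylsilyloxy)-2,6,6-trimethylcyclohex-2-en-1-one
Conditions: TBSCl, imidazole, DMF, rt
Reagents that add atoms: tert-butyldimethylsilyl chloride, CC(C)(C)[Si](C)(C)Cl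
Why: Imidazole-mediated silylation of a secondary allylic alcohol is routine and does not touch the stereocenter.

Step 3
Reactants: 3 (4S)-4-(tert-butyldimethylsilyloxy)-2,6,6-trimethylcyclohex-2-en-1-one; 4 ethynylmagnesium bromide
Product: 5 (4S)-4-(tert-butyldimethylsilyloxy)-1-ethynyl-2,6,6-trimethylcyclohex-2-en-1-ol (C1 epimer mixture)
Conditions: 4 (2 equiv), THF, 0 °C → rt; aq NH4Cl
Reagents that add atoms: none
Why: 1,2-Addition of the small alkynyl Grignard reagent to the hindered carbonyl should be clean because neither flank carries an α-hydrogen; the new tertiary carbinol center forms uncontrolled and is erased in step 4.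

Step 4
Reactants: 5 (4S)-4-(tert-butyldimethylsilyloxy)-1-ethynyl-2,6,6-trimethylcyclohex-2-en-1-ol
Product: 6 (2E)-2-[(4S)-4-(tert-butyldimethylsilyloxy)-2,6,6-trimethylcyclohex-2-en-1-ylidene]acetaldehyde
Conditions: MoO2(acac)2 (2 mol%), AuCl(PPh3) (2 mol%), AgOTf (2 mol%), toluene, rt
Reagents that add atoms: none
Why: Meyer–Schuster rearrangement, in which the molybdate ester and gold activation of the alkyne shift the hydroxyl to the alkyne terminus and the allenol tautomerizes to the enal; Rupe dehydration is excluded because the carbinol carbon has no β-hydrogen, and thermodynamic control should place the formyl group on the side of the gem-dimethyl carbon, away from the in-plane ring methyl.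

Step 5
Reactants: 6 the C11 enal; 7 triethyl 2-phosphonopropionate
Product: 8 ethyl (2E,4E)-4-[(4S)-4-(tert-butyldimethylsilyloxy)-2,6,6-trimethylcyclohex-2-en-1-ylidene]-2-methylbut-2-enoate
Conditions: 7, NaH, THF, 0 °C; then 6, 0 °C → rt
Reagents that add atoms: none
Why: Horner–Wadsworth–Emmons olefination of an unhindered enal with an α-methyl phosphonoacetate should give the E trisubstituted C8=C9 alkene under thermodynamic control of the oxaphosphetane.

Step 6
Reactants: 8 the C14 ester
Product: 9 (2E,4E)-4-[(4S)-4-(tert-butyldimethylsilyloxy)-2,6,6-trimethylcyclohex-2-en-1-ylidene]-2-methylbut-2-en-1-ol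
Conditions: iBu2AlH (2.2 equiv), CH2Cl2, −78 °C; aqueous work-up
Reagents that add atoms: none
Why: iBu2AlH reduces conjugated esters to allylic alcohols by 1,2-hydride delivery without touching the diene or the silyl ether.

Step 7
Reactants: 9 the C14 allylic alcohol
Product: 10 (2E,4E)-4-[(4S)-4-(tert-butyldimethylsilyloxy)-2,6,6-trimethylcyclohex-2-en-1-ylidene]-2-methylbut-2-enal
Conditions: MnO2 (excess), CH2Cl2, rt
Reagents that add atoms: none
Why: MnO2 oxidation of a primary allylic alcohol should stop at the aldehyde and keep the alkene geometry.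

Step 8
Reactants: 10 the C14 aldehyde; 11 (triphenylphosphoranylidene)acetaldehyde
Product: 12 (2E,4E,6E)-6-[(4S)-4-(tert-butyldimethylsilyloxy)-2,6,6-trimethylcyclohex-2-en-1-ylidene]-4-methylhexa-2,4-dienal
Conditions: 11 (1.3 equiv), toluene, 80 °C
Reagents that add atoms: none
Why: Wittig reaction with the stabilized formyl ylide should give the E C10=C11 alkene, and the vinylogous product aldehyde is less electrophilic than 10, which limits a second homologation.

Step 9
Reactants: 12 the C16 aldehyde; 7 triethyl 2-phosphonopropionate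
Product: 13 ethyl (2E,4E,6E,8E)-8-[(4S)-4-(tert-butyldimethylsilyloxy)-2,6,6-trimethylcyclohex-2-en-1-ylidene]-2,6-dimethylocta-2,4,6-trienoate
Conditions: 7, NaH, THF, 0 °C; then 12, 0 °C → rt
Reagents that add atoms: none
Why: A second E-selective Horner–Wadsworth–Emmons olefination sets the C12=C13 alkene with its methyl group.

Step 10
Reactants: 13 the C19 ester
Product: 14 (2E,4E,6E,8E)-8-[(4S)-4-(tert-butyldimethylsilyloxy)-2,6,6-trimethylcyclohex-2-en-1-ylidene]-2,6-dimethylocta-2,4,6-trien-1-ol
Conditions: iBu2AlH (2.2 equiv), CH2Cl2, −78 °C; aqueous work-up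
Reagents that add atoms: none
Why: 1,2-Reduction of the conjugated ester with iBu2AlH, as in step 6.

Step 11
Reactants: 14 the C19 allylic alcohol
Product: 15 (2E,4E,6E,8E)-8-[(4S)-4-(tert-butyldimethylsilyloxy)-2,6,6-trimethylcyclohex-2-en-1-ylidene]-2,6-dimethylocta-2,4,6-trienal (ring B C19 aldehyde)
Conditions: MnO2 (excess), CH2Cl2, rt
Reagents that add atoms: none
Why: MnO2 allylic oxidation, as in step 7, gives the pentaenal that has no α-hydrogen.

Step 12 (about half of 15 is taken on)
Reactants: 15 the ring B C19 aldehyde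
Product: 16 (2E,4E,6E,8E)-8-[(4S)-4-hydroxy-2,6,6-trimethylcyclohex-2-en-1-ylidene]-2,6-dimethylocta-2,4,6-trienal
Conditions: Bu4NF, AcOH (1:1), THF, rt
Reagents that add atoms: none
Why: Fluoride desilylation buffered with acetic acid should free the ring hydroxyl without base-induced damage to the polyenal.

Step 13
Reactants: 16 the C19 hydroxy aldehyde
Product: 17 (2E,4E,6E,8E)-2,6-dimethyl-8-[(4S)-2,6,6-trimethyl-4-(trimethylsilyloxy)cyclohex-2-en-1-ylidene]octa-2,4,6-trienal (ring A-side C19 aldehyde)
Conditions: TMSCl, imidazole, CH2Cl2, 0 °C; NaHCO3 work-up, used directly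
Reagents that add atoms: chlorotrimethylsilane, C[Si](C)(C)Cl
Why: Silylation gives a trimethylsilyl ether that removes the only acidic proton for the Grignard step and can later be cleaved by basic methanol in the presence of the TBS ether.

Step 14
Reactants: 17 the ring A-side C19 aldehyde (TMS ether); 4 ethynylmagnesium bromide; 15 the ring B C19 aldehyde (TBS ether)
Product: 20 C40 15,15'-yne-14,14'-diol (ring A 3-OTMS; ring B 3'-OTBS; C14/C14' epimers), via C21 ethynylcarbinol bromomagnesium alkoxide 18 (not isolated), via C21 alkynylmagnesium bromide alkoxide 19 (not isolated)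
Conditions: 4 (1.05 equiv), THF, −20 °C, slow addition of 17, then 0 °C; EtMgBr (1.0 equiv), 0 → 35 °C; 15 (1.0 equiv), 0 °C → rt; aq NH4Cl
Reagents that add atoms: none
Why: The magnesium acetylide adds 1,2 to the non-enolizable aldehyde 17 (C14–C15 bond) to give alkoxide 18; EtMgBr then removes the terminal alkyne proton with loss of ethane, and the carbon nucleophile 19 adds to aldehyde 15 (C15'–C14' bond). The closest known reaction type is the union of two polyenals through the acetylene bis-Grignard reagent in carotenoid synthesis, run here in sequence so that two different aldehydes are joined. No ring closes. The two new carbinol centers at C14 and C14' form without control and are removed in step 16. The step needs mono-addition in the first stage and carbonyl over conjugate attack: inverse slow addition at −20 °C keeps the acetylide in excess while the alkyne C–H of its adduct stays unmetalated, the aldehydes have no α-hydrogen, both ring hydroxyls are silylated so no proton quenches the reagents, and hard magnesium acetylides attack the carbonyl carbon. Any symmetrical ynediol from acetylide disproportionation carries two identical silyl groups and should separate by polarity after step 15.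

Step 15
Reactants: 20 the C40 ynediol bis(silyl ether) (crude)
Product: 21 C40 15,15'-yne-3,14,14'-triol 3'-TBS ether (C14/C14' epimers)
Conditions: K2CO3 (cat.), MeOH, 0 °C
Reagents that add atoms: none
Why: Base-catalyzed methanolysis cleaves the trimethylsilyl ether and leaves the far more hindered TBS ether, so the ring A carbinol alone is unveiled without acid.

Step 16
Reactants: 21 the C40 ynetriol mono-TBS ether
Product: 22 (3S,3'S)-3'-(tert-butyldimethylsilyloxy)-4',5'-didehydro-4,5'-retro-β,β-caroten-3-ol as a mixture of C14=C15/C15'=C14' geometric isomers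
Conditions: LiAlH4 (4 equiv), THF, 0 °C → rt; aqueous work-up
Reagents that add atoms: none
Why: Whiting reductive elimination, in which the alkoxyaluminate delivers hydride to the alkyne, the vinylalane expels the second oxygen to give an allenyl carbinol, and SN2' hydride displacement of the remaining oxygen leaves the conjugated diene; both carbinols are allylic, which favors elimination over simple alkyne reduction.

Step 17
Reactants: 22 the diene as isomer mixture
Product: 23 (3S,3'S,all-E)-3'-(tert-butyldimethylsilyloxy)-4',5'-didehydro-4,5'-retro-β,β-caroten-3-ol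
Conditions: I2 (1 mol%), CH2Cl2, rt, daylight
Reagents that add atoms: none
Why: Iodine-catalyzed E/Z equilibration through reversible iodine-atom addition should funnel the polyene to the all-E isomer, the usual thermodynamic endpoint for carotenoids.

Step 18
Reactants: 23 the all-E ring A carbinol
Product: 24 (3'S,all-E)-3'-(tert-butyldimethylsilyloxy)-4',5'-didehydro-4,5'-retro-β,β-caroten-3-one
Conditions: MnO2 (excess), CH2Cl2, rt
Reagents that add atoms: none
Why: MnO2 oxidation of the only free hydroxyl, a secondary allylic carbinol conjugated with the polyene, gives the ring A enone while the ring B oxygen stays silylated.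

Step 19
Reactants: 24 the ring A ketone TBS ether
Product: 25 (3'S,all-E)-3'-hydroxy-4',5'-didehydro-4,5'-retro-β,β-caroten-3-one (target)
Conditions: Bu4NF, AcOH (1:1), THF, rt
Reagents that add atoms: none
Why: Buffered fluoride desilylation removes the TBS group without acid that could ionize the allylic C3' carbinol and without free base that could enolize the ring A ketone.

**Compound list**

1 | ketoisophorone (2,6,6-trimethylcyclohex-2-ene-1,4-dione) | CC1=CC(=O)CC(C)(C)C1=O | starting material
2 | (4S)-4-hydroxy-2,6,6-trimethylcyclohex-2-en-1-one | CC1=C[C@@H](O)CC(C)(C)C1=O | intermediate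
3 | (4S)-4-(tert-butyldimethylsilyloxy)-2,6,6-trimethylcyclohex-2-en-1-one | CC1=C[C@@H](O[Si](C)(C)C(C)(C)C)CC(C)(C)C1=O | intermediate
4 | ethynylmagnesium bromide (THF solution) | C#C[Mg]Br | starting material
5 | (4S)-4-(tert-butyldimethylsilyloxy)-1-ethynyl-2,6,6-trimethylcyclohex-2-en-1-ol, C1 epimer mixture | CC1=C[C@@H](O[Si](C)(C)C(C)(C)C)CC(C)(C)C1(O)C#C | intermediate
6 | (2E)-2-[(4S)-4-(tert-butyldimethylsilyloxy)-2,6,6-trimethylcyclohex-2-en-1-ylidene]acetaldehyde (formyl syn to the gem-dimethyl carbon) | CC1=C[C@@H](O[Si](C)(C)C(C)(C)C)CC(C)(C)\C1=C/C=O | intermediate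
7 | triethyl 2-phosphonopropionate | CCOC(=O)C(C)P(=O)(OCC)OCC | starting material
8 | ethyl (2E,4E)-4-[(4S)-4-(tert-butyldimethylsilyloxy)-2,6,6-trimethylcyclohex-2-en-1-ylidene]-2-methylbut-2-enoate | CC1=C[C@@H](O[Si](C)(C)C(C)(C)C)CC(C)(C)\C1=C/C=C(C)/C(=O)OCC | intermediate
9 | (2E,4E)-4-[(4S)-4-(tert-butyldimethylsilyloxy)-2,6,6-trimethylcyclohex-2-en-1-ylidene]-2-methylbut-2-en-1-ol | CC1=C[C@@H](O[Si](C)(C)C(C)(C)C)CC(C)(C)\C1=C/C=C(C)/CO | intermediate
10 | (2E,4E)-4-[(4S)-4-(tert-butyldimethylsilyloxy)-2,6,6-trimethylcyclohex-2-en-1-ylidene]-2-methylbut-2-enal | CC1=C[C@@H](O[Si](C)(C)C(C)(C)C)CC(C)(C)\C1=C/C=C(C)/C=O | intermediate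
11 | (triphenylphosphoranylidene)acetaldehyde | O=CC=P(c1ccccc1)(c1ccccc1)c1ccccc1 | starting material
12 | (2E,4E,6E)-6-[(4S)-4-(tert-butyldimethylsilyloxy)-2,6,6-trimethylcyclohex-2-en-1-ylidene]-4-methylhexa-2,4-dienal | CC1=C[C@@H](O[Si](C)(C)C(C)(C)C)CC(C)(C)\C1=C/C=C(C)/C=C/C=O | intermediate
13 | ethyl (2E,4E,6E,8E)-8-[(4S)-4-(tert-butyldimethylsilyloxy)-2,6,6-trimethylcyclohex-2-en-1-ylidene]-2,6-dimethylocta-2,4,6-trienoate | CC1=C[C@@H](O[Si](C)(C)C(C)(C)C)CC(C)(C)\C1=C/C=C(C)/C=C/C=C(C)/C(=O)OCC | intermediate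
14 | (2E,4E,6E,8E)-8-[(4S)-4-(tert-butyldimethylsilyloxy)-2,6,6-trimethylcyclohex-2-en-1-ylidene]-2,6-dimethylocta-2,4,6-trien-1-ol | CC1=C[C@@H](O[Si](C)(C)C(C)(C)C)CC(C)(C)\C1=C/C=C(C)/C=C/C=C(C)/CO | intermediate
15 | (2E,4E,6E,8E)-8-[(4S)-4-(tert-butyldimethylsilyloxy)-2,6,6-trimethylcyclohex-2-en-1-ylidene]-2,6-dimethylocta-2,4,6-trienal (ring B C19 aldehyde) | CC1=C[C@@H](O[Si](C)(C)C(C)(C)C)CC(C)(C)\C1=C/C=C(C)/C=C/C=C(C)/C=O | intermediate
16 | (2E,4E,6E,8E)-8-[(4S)-4-hydroxy-2,6,6-trimethylcyclohex-2-en-1-ylidene]-2,6-dimethylocta-2,4,6-trienal | CC1=C[C@@H](O)CC(C)(C)\C1=C/C=C(C)/C=C/C=C(C)/C=O | intermediate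
17 | (2E,4E,6E,8E)-2,6-dimethyl-8-[(4S)-2,6,6-trimethyl-4-(trimethylsilyloxy)cyclohex-2-en-1-ylidene]octa-2,4,6-trienal (ring A-side C19 aldehyde) | CC1=C[C@@H](O[Si](C)(C)C)CC(C)(C)\C1=C/C=C(C)/C=C/C=C(C)/C=O | intermediate
18 | bromomagnesium alkoxide of the C21 ethynyl carbinol from 17 (C14 epimers) | CC1=C[C@@H](O[Si](C)(C)C)CC(C)(C)\C1=C/C=C(C)/C=C/C=C(C)/C(O[Mg]Br)C#C | intermediate
19 | C15'-bromomagnesium acetylide of alkoxide 18 | CC1=C[C@@H](O[Si](C)(C)C)CC(C)(C)\C1=C/C=C(C)/C=C/C=C(C)/C(O[Mg]Br)C#C[Mg]Br | intermediate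
20 | C40 15,15'-yne-14,14'-diol, ring A 3-OTMS, ring B 3'-OTBS, (3S,3'S), chain alkenes all E, C14/C14' epimers | CC1=C[C@@H](O[Si](C)(C)C)CC(C)(C)\C1=C/C=C(C)/C=C/C=C(C)/C(O)C#CC(O)/C(C)=C/C=C/C(C)=C/C=C1/C(C)=C[C@@H](O[Si](C)(C)C(C)(C)C)CC1(C)C | intermediate
21 | C40 15,15'-yne-3,14,14'-triol 3'-TBS ether, (3S,3'S), C14/C14' epimers | CC1=C[C@@H](O)CC(C)(C)\C1=C/C=C(C)/C=C/C=C(C)/C(O)C#CC(O)/C(C)=C/C=C/C(C)=C/C=C1/C(C)=C[C@@H](O[Si](C)(C)C(C)(C)C)CC1(C)C | intermediate
22 | (3S,3'S)-3'-(tert-butyldimethylsilyloxy)-4',5'-didehydro-4,5'-retro-β,β-caroten-3-ol, C14=C15 and C15'=C14' geometry not yet uniform | CC1=C[C@@H](O)CC(C)(C)\C1=C/C=C(C)/C=C/C=C(C)/C=CC=C/C(C)=C/C=C/C(C)=C/C=C1/C(C)=C[C@@H](O[Si](C)(C)C(C)(C)C)CC1(C)C | intermediate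
23 | (3S,3'S,all-E)-3'-(tert-butyldimethylsilyloxy)-4',5'-didehydro-4,5'-retro-β,β-caroten-3-ol | CC1=C[C@@H](O)CC(C)(C)\C1=C/C=C(C)/C=C/C=C(C)/C=C/C=C/C(C)=C/C=C/C(C)=C/C=C1/C(C)=C[C@@H](O[Si](C)(C)C(C)(C)C)CC1(C)C | intermediate
24 | (3'S,all-E)-3'-(tert-butyldimethylsilyloxy)-4',5'-didehydro-4,5'-retro-β,β-caroten-3-one | CC1=CC(=O)CC(C)(C)\C1=C/C=C(C)/C=C/C=C(C)/C=C/C=C/C(C)=C/C=C/C(C)=C/C=C1/C(C)=C[C@@H](O[Si](C)(C)C(C)(C)C)CC1(C)C | intermediate
25 | (3'S,all-E)-3'-hydroxy-4',5'-didehydro-4,5'-retro-β,β-caroten-3-one (CNP0279160.1) | CC1=CC(=O)CC(C)(C)\C1=C/C=C(C)/C=C/C=C(C)/C=C/C=C/C(C)=C/C=C/C(C)=C/C=C1/C(C)=C[C@@H](O)CC1(C)C | target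

**Count**

Total steps: 19. Longest linear sequence: 19 steps (1 → 15 → 17 → 20 → 25; the ring A partner 17 is made from the ring B aldehyde 15, so every step lies on one line).

**Steps most likely to fail**

Step 14. The 1:1:1 stoichiometry may be lost: ethynylmagnesium bromide can disproportionate to the bis-Grignard reagent, or the first addition can stay incomplete, so that symmetrical ynediols and ethyl carbinols form in place of the mixed product. The fallback uses a blocked acetylene so that double addition is structurally impossible. It sets out from 15: lithium (trimethylsilyl)acetylide (Me3SiC≡CH, n-BuLi, THF, −78 °C) adds once to give the C-silylated C21 alkynol F1. K2CO3 in MeOH frees the alkyne terminus to give the C21 ethynyl carbinol F2. Its dilithio derivative (n-BuLi, 2 equiv, THF, −78 °C) then adds to 17. The same C14–C15 and C15'–C14' bonds are made, and the route is rejoined at 20.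

Step 4. Ionization at the doubly activated (allylic and propargylic) tertiary carbinol may compete with the 1,3-shift, leading to allylic transposition toward the ring or to elimination. The fallback moves the activation from the carbinol to an electron-rich alkyne. It sets out from 3: lithium ethoxyacetylide (ethoxyacetylene, n-BuLi, THF, −78 °C) gives the ethoxyalkynyl carbinol F3. Catalytic Sc(OTf)3 in CH2Cl2/EtOH effects the Meyer–Schuster shift of the ynol ether under very mild conditions to the ethyl cyclohexenylideneacetate F4. iBu2AlH reduces it to the cyclohexenylidene ethanol F5, and MnO2 oxidation rejoins the route at 6.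

Step 16. Hydride transfer may stop after the first hydroalumination (ene-diol stage), or the elimination may run with scrambled geometry and partial reduction of the polyene. The fallback separates alkyne reduction from deoxygenation. It sets out from 20: semi-hydrogenation over Pd/CaCO3 poisoned with Pb(OAc)2 (Lindlar catalyst) with quinoline gives the (15Z)-ene-14,14'-diol F6. Low-valent titanium prepared from TiCl3 and LiAlH4 in THF effects reductive 1,4-elimination of the ene-diol to the diene bis(silyl ether) F7; the ring hydroxyls stay silylated so that no free allylic alcohol meets the titanium reagent. K2CO3 in MeOH removes the trimethylsilyl group and rejoins the route at 22.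

**Further compounds**

F1 | step 14 | C-trimethylsilyl C21 alkynol from 15 (3-OTBS, C14 epimers) | CC1=C[C@@H](O[Si](C)(C)C(C)(C)C)CC(C)(C)\C1=C/C=C(C)/C=C/C=C(C)/C(O)C#C[Si](C)(C)C
F2 | step 14 | C21 ethynyl carbinol from 15 (3-OTBS, C14 epimers) | CC1=C[C@@H](O[Si](C)(C)C(C)(C)C)CC(C)(C)\C1=C/C=C(C)/C=C/C=C(C)/C(O)C#C
F3 | step 4 | (4S)-4-(tert-butyldimethylsilyloxy)-1-(ethoxyethynyl)-2,6,6-trimethylcyclohex-2-en-1-ol | CC1=C[C@@H](O[Si](C)(C)C(C)(C)C)CC(C)(C)C1(O)C#COCC
F4 | step 4 | ethyl (2E)-2-[(4S)-4-(tert-butyldimethylsilyloxy)-2,6,6-trimethylcyclohex-2-en-1-ylidene]acetate | CC1=C[C@@H](O[Si](C)(C)C(C)(C)C)CC(C)(C)\C1=C/C(=O)OCC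
F5 | step 4 | (2E)-2-[(4S)-4-(tert-butyldimethylsilyloxy)-2,6,6-trimethylcyclohex-2-en-1-ylidene]ethanol | CC1=C[C@@H](O[Si](C)(C)C(C)(C)C)CC(C)(C)\C1=C/CO
F6 | step 16 | C40 (15Z)-ene-14,14'-diol, ring A 3-OTMS, ring B 3'-OTBS (C14/C14' epimers) | CC1=C[C@@H](O[Si](C)(C)C)CC(C)(C)\C1=C/C=C(C)/C=C/C=C(C)/C(O)/C=C\C(O)/C(C)=C/C=C/C(C)=C/C=C1/C(C)=C[C@@H](O[Si](C)(C)C(C)(C)C)CC1(C)C
F7 | step 16 | (3S,3'S)-3-(trimethylsilyloxy)-3'-(tert-butyldimethylsilyloxy)-4',5'-didehydro-4,5'-retro-β,β-carotene, central diene geometry not yet uniform | CC1=C[C@@H](O[Si](C)(C)C)CC(C)(C)\C1=C/C=C(C)/C=C/C=C(C)/C=CC=C/C(C)=C/C=C/C(C)=C/C=C1/C(C)=C[C@@H](O[Si](C)(C)C(C)(C)C)CC1(C)C
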